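## Analysis of the target

Mollicellin B is a tetracyclic depsidone. Ring A, an orsellinate-type benzene, and ring B are joined on neighbouring carbons by an aryl ester and a diaryl ether, which closes the seven-membered dioxepinone ring C. Ring B is also fused to ring D, a 2,2-dimethyl-2,3-dihydropyran-4-one, so rings B and D form a chroman-4-one.

In benzoate locants ring A carries the lactone carbonyl at C1, the ether oxygen at C2, formyl at C3, hydroxyl at C4, hydrogen at C5 and methyl at C6. In chromanone locants ring B carries the ketone carbon at C4a, methyl at C5, the ester oxygen at C6, the ether oxygen at C7, hydrogen at C8 and the ring D oxygen at C8a.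

There is no stereocenter: the only sp3 ring atoms are a CH2 and a carbon with two methyl groups. Every problem is therefore one of regiochemistry.

The sensitive groups are the salicylaldehyde unit, the aryl ester of ring C (open to nucleophiles) and the β-aryloxy ketone of ring D (opens reversibly under strong base).

Three things make the synthesis hard. Each benzene ring keeps only one hydrogen. The ester joins a doubly ortho-substituted acid to a doubly ortho-substituted phenol. The ring D ketone sits on C4a, wedged between the C5 methyl and the oxygen-bearing C8a, a site that electrophilic acylation of a ring B phenol does not single out.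

The strategy rests on one feature: the oxygens on C6 and C8a of ring B are para to each other. At the quinone oxidation level ring B is a 2-aryloxy-6-methyl-1,4-benzoquinone, and its only unsubstituted, non-deactivated carbon is the future C4a. Acylation of that quinone also returns two phenols, one beside the new ketone for ring D and one at C6 for the lactone.

## Retrosynthetic reasoning

**17 from 16.** The last bond cut is the O–CH3 bond of a methyl ether on the ring A hydroxyl. The hydroxyl stays masked throughout so that ring A offers only one phenol to the ether-forming step and none to the lactonisation. The ortho formyl group of 16 gives a chelation handle, so this one ether can be cleaved by a Lewis acid beside the lactone, the diaryl ether and the ring D ether.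

**16 from 15.** The C3–CHO bond of ring A is cut back to a C–Br bond. An aryl aldehyde would hand its formyl hydrogen to an excited quinone and would not survive the oxidation that makes the carboxyl group. Bromine is inert to visible light, acid and carbodiimide. The forward reaction is a palladium-catalysed reductive carbonylation on a substrate that no longer has a free OH.

**15 from 14 from 13.** The lactone C(=O)–O bond of ring C is cut, giving hydroxy acid 14 and, one step further back, its tert-butyl ester 13. Esterifying these two hindered partners intermolecularly would be poor. With the ether bridge in place the acid and the C6 phenol are held for a seven-membered closure. The tert-butyl ester comes off by acid without attack at the crowded carbonyl.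

**13 from 10 and 11.** Two bonds of ring D are cut: C4a–C4 (aryl to acyl) and O1–C2 (phenol oxygen to the dimethyl carbon). Ring B goes back to the quinone level. This leaves quinone 10 and the five-carbon enal 11. The cut is made here because the quinone turns the hard position next to the methyl into the only reactive CH. The reaction also returns the two phenols needed for ring D and ring C. The forward step must acylate one carbon of 10 and then add the neighbouring phenol to the enone.

**10 from 7 and 9.** The diaryl ether is cut on the quinone side. Phenol 7 acts as nucleophile and bromoquinone 9 as a vinylogous acyl bromide. This fixes which ring B oxygen becomes the ether without any protecting group on ring B.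

**9 from 8.** The quinone is cut back to phenol 8, which has a free para position and both ortho positions blocked. A single oxidation installs the second oxygen.

**7 from 1 via 6, 5, 4, 3 and 2.** Ring A is taken back through the acid 6, the salicylaldehyde 5, the dimethoxy aldehyde 4 and the bromide 3 to 1. The bromine sits between the two oxygens, so it is placed first, through the aryllithium 2. Formylation of the symmetrical 3 can then give only one aldehyde. The aldehyde supplies the carboxyl carbon and directs cleavage of the one ortho methyl ether that becomes the ether oxygen.

## Alternatives that were turned down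

**Alternative 1: oxidative para-lactonisation.**
- Disconnection: the bond from the lactone oxygen to ring B is cut to a C–H bond. The precursor is the diaryl ether acid A2, whose ring B is a meta-hydroxy, meta-methyl phenyl ether.
- Forward key step: a trivalent iodine diacetate in a fluorinated alcohol (or an anode) oxidises the ring B phenol. The ring A carboxyl attacks the para carbon and proton loss gives the tricyclic depsidone phenol A1.
- For it: ring B needs no prefunctionalisation, the formyl group can be carried from the start, and ring C closes by a C–H/O–H coupling. Up to the tricycle it is shorter than the chosen route and stronger on step economy.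
- Against it: the ether oxygen of A2 has two ortho carbons, one para and one ortho to the hydroxyl. Both are activated in the oxidised phenol and both are reachable through a seven-membered ring, so an isomeric lactone is a real competitor. A1 is a para-acyloxyphenol and is easier to oxidise than A2, which invites over-oxidation to quinone-type products.
- Against it, ring D: A1 still lacks ring D. It would have to be acylated between its hydroxyl and its methyl, with a second ortho position free and an aldehyde and a lactone present.
- Comparison: the chosen route is longer to the tricycle but fixes both oxygen positions and the site of ring D through the quinone.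

**Alternative 2: tethered benzannulation.**
- Disconnection: ring A is taken apart into four bonds. The precursor A4 carries a diazo ketoester on one ring B oxygen and an ynol ether on the neighbouring one.
- Forward key step: irradiation triggers a Wolff shift of the isopropenyl group to an aryloxycarbonyl(isopropenyl)ketene. The ketene adds to the tethered ynol ether. The cyclobutenone opens and a six-electron closure with tautomerisation gives A3, the target with the formyl carbon as a silyl-protected hydroxymethyl group.
- For it: the substitution pattern of ring A follows from the pericyclic sequence and the polarity of the ynol ether, and ring C forms in the same event. It builds more bonds and rings in one step than the chosen key step and is stronger on that point.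
- Against it: A4 is costly. The two adjacent ring B oxygens must be told apart. One must become a fragile aryl alkynyl ether by strong-base chemistry beside a ketone. The other must be acylated with a diazo β-keto acid carrying a polymerisable enone.
- Against it, the key step: the cycloaddition must close a seven-membered ring against ketene dimerisation, and ultraviolet light meets the chromanone chromophore.
- Against it, what remains: the chromanone half of A4 still needs its ketone placed next to the methyl, which this key step does not solve. A3 needs two more steps to reach the aldehyde.
- Comparison: the chosen route has a less ambitious key step, but robust intermediates, cheap arenes and a solution to the ring D problem.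

**Alternative 3: ketene capture and aldol aromatisation.**
- Disconnection: the ester C(=O)–O bond and one C–C bond of ring A are cut. The precursors are diketo-dioxinone A7 and fluorochromanone phenol A6.
- Forward key step: thermolysis of A7 releases an acylketene, which the phenol of A6 captures. Base then acid closes the triketo ester by aldol condensation and aromatisation to the depside A5.
- For it: the hindered aryl ester forms under neutral conditions without a coupling reagent, arguably more gently than a carbodiimide closure. Ring A comes from an acyclic chain. The fluorine of A6 is para to the chromanone carbonyl carbon, which makes a later substitution closure of the ether plausible.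
- Against it, after A5: the ether must close by aromatic substitution on a ring with two oxygen donors and one activating carbonyl, under base and heat that threaten the aryl ester. Formylation must then go between the ether oxygen and the remaining hydroxyl and not to the less hindered carbon next to the methyl.
- Against it, before A5: the triketo aryl ester can expel the phenoxide of A6 by cyclising through oxygen instead of undergoing the aldol. A6 itself needs the ketone next to the methyl and is not commercial.
- Comparison: the chosen route forms the ether first, by a facile substitution on a quinone, and the ester last, intramolecularly. It uses that same quinone to place ring D.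

Key step: step 8

Remark: titanium and boron chelates that exist only until aqueous work-up are treated as part of the work-up and are not numbered.

## Route

Step 1
Reactants: 1 3,5-dimethoxytoluene
Product: 3 2-bromo-1,3-dimethoxy-5-methylbenzene, via 2,6-dimethoxy-4-methylphenyllithium 2 (not isolated)
Conditions: n-BuLi, THF, 0 °C to rt; then BrCH2CH2Br, −78 °C to rt
Reagents that add atoms: 1,2-dibromoethane, BrCCBr
Why: Directed ortho-metalation; the two methoxy groups together direct lithiation to the carbon between them, and the aryllithium takes bromine from 1,2-dibromoethane with loss of ethene, placing bromine where electrophilic bromination would not.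

Step 2
Reactants: 3 2-bromo-1,3-dimethoxy-5-methylbenzene
Product: 4 3-bromo-2,4-dimethoxy-6-methylbenzaldehyde
Conditions: Cl2CHOCH3, TiCl4, CH2Cl2, −10 to 0 °C; then ice/aq. HCl
Reagents that add atoms: dichloromethyl methyl ether, COC(Cl)Cl (formyl carbon); water, O (formyl oxygen on hydrolytic work-up)
Why: Rieche formylation (Friedel–Crafts type); the two free ring positions are equivalent by symmetry and each is para to one methoxy and ortho to the other, so only one aldehyde can form.

Step 3
Reactants: 4 3-bromo-2,4-dimethoxy-6-methylbenzaldehyde
Product: 5 3-bromo-2-hydroxy-4-methoxy-6-methylbenzaldehyde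
Conditions: BCl3 (1.2 equiv), CH2Cl2, −78 to 0 °C; aq. work-up
Reagents that add atoms: none
Why: Chelation-controlled demethylation; BCl3 bridges the formyl oxygen and the ortho methoxy oxygen and cleaves only that ether, while the para methoxy group cannot chelate and stays.

Step 4
Reactants: 5 3-bromo-2-hydroxy-4-methoxy-6-methylbenzaldehyde
Product: 6 3-bromo-2-hydroxy-4-methoxy-6-methylbenzoic acid
Conditions: NaClO2, NaH2PO4, 2-methyl-2-butene (excess), t-BuOH/H2O, 0 °C to rt
Reagents that add atoms: sodium chlorite, [Na+].[O-]Cl=O
Why: Pinnick oxidation; buffered chlorite converts the aldehyde to the acid without touching the aryl bromide or the ether, and the alkene traps HOCl before it can chlorinate the phenol ring.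

Step 5
Reactants: 6 3-bromo-2-hydroxy-4-methoxy-6-methylbenzoic acid
Product: 7 tert-butyl 3-bromo-2-hydroxy-4-methoxy-6-methylbenzoate
Conditions: Cl3CC(=NH)Ot-Bu (2 equiv), CH2Cl2/cyclohexane, rt
Reagents that add atoms: tert-butyl 2,2,2-trichloroacetimidate, CC(C)(C)OC(=N)C(Cl)(Cl)Cl
Why: Imidate esterification; the acid protonates the imidate and the carboxylate oxygen is alkylated by the tert-butyl cation equivalent, so no nucleophile has to reach the crowded carbonyl carbon, and the hydrogen-bonded, doubly flanked phenol is not alkylated without a Lewis acid.

Step 6
Reactants: 8 2-bromo-6-methylphenol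
Product: 9 2-bromo-6-methyl-1,4-benzoquinone
Conditions: ON(SO3K)2 (Fremy's salt, 2.5 equiv), KH2PO4, H2O/acetone, 0 °C to rt
Reagents that add atoms: potassium nitrosodisulfonate ON(SO3K)2, [K+].[K+].[O]N(S(=O)(=O)[O-])S(=O)(=O)[O-]
Why: Teuber oxidation; the nitroxyl radical oxidises a phenol with a free para position to the para-quinone, and both ortho positions are substituted, so no ortho-quinone can form.

Step 7
Reactants: 7 tert-butyl 3-bromo-2-hydroxy-4-methoxy-6-methylbenzoate; 9 2-bromo-6-methyl-1,4-benzoquinone
Product: 10 tert-butyl 3-bromo-4-methoxy-6-methyl-2-[(5-methyl-3,6-dioxocyclohexa-1,4-dien-1-yl)oxy]benzoate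
Conditions: Cs2CO3 (1.1 equiv), CH3CN, 0 °C to rt
Reagents that add atoms: none
Why: Addition–elimination on a haloquinone (nucleophilic vinylic substitution); the phenoxide adds to the bromine-bearing carbon, which is the β-carbon of a vinylogous acyl bromide, and bromide leaves, and the electron-poor phenoxide of 7 is a poor reductant for the quinone.

Step 8
Reactants: 10 tert-butyl 3-bromo-4-methoxy-6-methyl-2-[(5-methyl-3,6-dioxocyclohexa-1,4-dien-1-yl)oxy]benzoate; 11 3-methylbut-2-enal
Product: 13 tert-butyl 3-bromo-2-[(6-hydroxy-2,2,5-trimethyl-4-oxochroman-7-yl)oxy]-4-methoxy-6-methylbenzoate, via acylhydroquinone 12 (not isolated)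
Conditions: 11 (5 equiv), PhCF3 (degassed, 0.02 M), blue LEDs (450 nm), rt; then DBU (0.2 equiv), rt, dark, Ar
Reagents that add atoms: none
Why: Blue light excites the quinone of 10, its triplet abstracts the formyl hydrogen of 11 (a polarity-matched transfer from a hydridic C–H to an electrophilic oxygen), the acyl radical bonds to a ring carbon by radical-pair collapse or by addition to a ground-state quinone with hydrogen return, and tautomerisation gives acylhydroquinone 12 with no net redox change. The closest known reaction type is the photochemical Friedel–Crafts-type acylation of 1,4-quinones with aldehydes, enals included. The step needs site selectivity among the quinone carbons: C2 and C3 belong to a vinylogous ester whose aryloxy oxygen makes C3 electron-rich, so the nucleophilic acyl radical avoids them, C6 bears the methyl and could not re-aromatise, and this leaves C5, the CH next to the methyl and β to the carbonyl that is not conjugated with the aryloxy oxygen. It also needs the formyl hydrogen of 11 to react in preference to its allylic hydrogens and its electron-poor double bond, and at 450 nm neither the aryl bromide nor the product absorbs. With the light off, DBU deprotonates the phenol hydrogen-bonded to the new ketone, and this oxygen adds to the dimethyl-substituted enone terminus, closing ring D by a 6-endo-trig oxa-Michael addition. The other phenol is meta to the acyl group and cannot reach the enone, so it is kept for the lactone. No stereocenter forms, because the new quaternary carbon bears two methyl groups.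

Step 9
Reactants: 13 tert-butyl 3-bromo-2-[(6-hydroxy-2,2,5-trimethyl-4-oxochroman-7-yl)oxy]-4-methoxy-6-methylbenzoate
Product: 14 3-bromo-2-[(6-hydroxy-2,2,5-trimethyl-4-oxochroman-7-yl)oxy]-4-methoxy-6-methylbenzoic acid
Conditions: CF3CO2H/CH2Cl2 (1:4), 0 °C to rt
Reagents that add atoms: none
Why: Acidolysis of a tert-butyl ester by alkyl–oxygen cleavage; the reaction runs through the tert-butyl cation and is indifferent to crowding at the carbonyl, and the methyl ether, aryl bromide and chromanone are stable to CF3CO2H.

Step 10
Reactants: 14 3-bromo-2-[(6-hydroxy-2,2,5-trimethyl-4-oxochroman-7-yl)oxy]-4-methoxy-6-methylbenzoic acid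
Product: 15 bromo depsidone (the mollicellin B ring system with bromine in place of the formyl group and methoxy in place of the ring A hydroxyl)
Conditions: DCC (1.5 equiv), DMAP (0.2 equiv), CH2Cl2 (0.005 M), rt
Reagents that add atoms: none
Why: Steglich-type lactonisation; the carbodiimide activates the acid, DMAP relays the acyl group, and the diaryl ether holds the only phenol beside it so that ring C closes 7-exo-trig, with high dilution suppressing dimer formation.

Step 11
Reactants: 15 bromo depsidone
Product: 16 O-methylmollicellin B (ring A hydroxyl as methyl ether)
Conditions: Pd(OAc)2 (5 mol %), n-BuP(1-adamantyl)2 (15 mol %), CO (5 bar), Et3SiH (2 equiv), Na2CO3, DMF, 90 °C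
Reagents that add atoms: carbon monoxide, [C-]#[O+]
Why: Palladium-catalysed reductive carbonylation of an aryl bromide; zerovalent palladium inserts into the C–Br bond, CO insertion gives the aroyl palladium bromide, Et3SiH delivers hydride and the aldehyde is released, with the bulky electron-rich phosphine chosen for the doubly ortho-substituted bromide and no OH or NH present to intercept the acyl palladium.

Step 12
Reactants: 16 O-methylmollicellin B
Product: 17 mollicellin B
Conditions: BCl3 (3 equiv), CH2Cl2, −78 to 0 °C; aq. work-up
Reagents that add atoms: none
Why: Chelation-controlled demethylation as in step 3; the new formyl group and the adjacent methoxy oxygen form the boron chelate and only this ether is cleaved, while the lactone carbonyl has no ortho methoxy group and the diaryl ether and the ring D ether are not activated at this temperature.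

## Compound list

1 | 3,5-dimethoxytoluene | COc1cc(C)cc(OC)c1 | starting material
2 | 2,6-dimethoxy-4-methylphenyllithium | [Li]c1c(OC)cc(C)cc1OC | intermediate (not isolated)
3 | 2-bromo-1,3-dimethoxy-5-methylbenzene | COc1cc(C)cc(OC)c1Br | intermediate
4 | 3-bromo-2,4-dimethoxy-6-methylbenzaldehyde | COc1cc(C)c(C=O)c(OC)c1Br | intermediate
5 | 3-bromo-2-hydroxy-4-methoxy-6-methylbenzaldehyde | COc1cc(C)c(C=O)c(O)c1Br | intermediate
6 | 3-bromo-2-hydroxy-4-methoxy-6-methylbenzoic acid | COc1cc(C)c(C(=O)O)c(O)c1Br | intermediate
7 | tert-butyl 3-bromo-2-hydroxy-4-methoxy-6-methylbenzoate | COc1cc(C)c(C(=O)OC(C)(C)C)c(O)c1Br | intermediate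
8 | 2-bromo-6-methylphenol | Cc1cccc(Br)c1O | starting material
9 | 2-bromo-6-methyl-1,4-benzoquinone | CC1=CC(=O)C=C(Br)C1=O | intermediate
10 | tert-butyl 3-bromo-4-methoxy-6-methyl-2-[(5-methyl-3,6-dioxocyclohexa-1,4-dien-1-yl)oxy]benzoate | CC(C)(C)OC(=O)c1c(C)cc(OC)c(Br)c1OC1=CC(=O)C=C(C)C1=O | intermediate
11 | 3-methylbut-2-enal | CC(C)=CC=O | starting material
12 | tert-butyl 3-bromo-2-[2,5-dihydroxy-3-methyl-4-(3-methylbut-2-enoyl)phenoxy]-4-methoxy-6-methylbenzoate (acylhydroquinone) | CC(C)(C)OC(=O)c1c(C)cc(OC)c(Br)c1Oc1cc(O)c(C(=O)C=C(C)C)c(C)c1O | intermediate (not isolated)
13 | tert-butyl 3-bromo-2-[(6-hydroxy-2,2,5-trimethyl-4-oxochroman-7-yl)oxy]-4-methoxy-6-methylbenzoate | CC(C)(C)OC(=O)c1c(C)cc(OC)c(Br)c1Oc1cc2OC(C)(C)CC(=O)c2c(C)c1O | intermediate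
14 | 3-bromo-2-[(6-hydroxy-2,2,5-trimethyl-4-oxochroman-7-yl)oxy]-4-methoxy-6-methylbenzoic acid | OC(=O)c1c(C)cc(OC)c(Br)c1Oc1cc2OC(C)(C)CC(=O)c2c(C)c1O | intermediate
15 | bromo depsidone (mollicellin B ring system, Br for CHO, OCH3 for the ring A OH) | Cc1cc(OC)c(Br)c2c1C(=O)Oc1c(cc3c(c1C)C(=O)CC(C)(C)O3)O2 | intermediate
16 | O-methylmollicellin B | Cc1cc(OC)c(C=O)c2c1C(=O)Oc1c(cc3c(c1C)C(=O)CC(C)(C)O3)O2 | intermediate
17 | mollicellin B | Cc1cc(O)c(C=O)c2c1C(=O)Oc1c(cc3c(c1C)C(=O)CC(C)(C)O3)O2 | target

## Step count and least certain steps

Total step count: 12. Longest linear sequence: 11 steps (steps 1 to 5 and 7 to 12, from 1). The quinone branch adds step 6.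

**Step 8 (key step).**
- Most likely failure: the excited aryloxyquinone returns to the ground state without abstracting hydrogen. The electron-rich aryl ether can quench the triplet by intramolecular charge transfer, and an alkoxy-substituted quinone triplet has less n,π* character than the parent.
- Further failure modes: collapse of the radical pair at oxygen (ester formation instead of C-acylation) and some acylation beside the aryloxy group.
- Fallback: it sets out from 10 and does not excite the quinone. Reduction of 10 with Na2S2O4 (EtOAc/H2O) should give the hydroquinone tert-butyl 3-bromo-2-(2,5-dihydroxy-3-methylphenoxy)-4-methoxy-6-methylbenzoate F1. Its unhindered phenol, the one with two free ortho positions, should be acylated selectively with 3-methylbut-2-enoyl chloride and pyridine at −20 °C to give tert-butyl 3-bromo-2-{2-hydroxy-3-methyl-5-[(3-methylbut-2-enoyl)oxy]phenoxy}-4-methoxy-6-methylbenzoate F2. A photo-Fries rearrangement of F2 (Pyrex-filtered mercury lamp, benzene) then moves the acyl group to an ortho carbon. The para carbon is blocked, and the ortho carbon beside the bulky aryloxy group is the more hindered, so migration next to the methyl should be competitive. This returns to the route at 12, which is closed to 13 with DBU as in step 8.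
- Weakness of the fallback: the ortho selectivity is not secured and a regioisomer may have to be separated.

**Step 7.**
- Most likely failure: attack of the phenoxide at a ring CH instead of the bromine-bearing carbon (cine substitution, or conjugate addition followed by redox exchange with a second quinone). Base-induced decay of the quinone is also possible, because the doubly flanked phenoxide is a slow nucleophile.
- Fallback: it sets out from 9 and forms the ether at the arene oxidation level. Na2S2O4 should reduce 9 to 2-bromo-6-methylbenzene-1,4-diol F3. Dimethyl sulfate and K2CO3 in acetone should give 1-bromo-2,5-dimethoxy-3-methylbenzene F4. Bromine–lithium exchange (n-BuLi, THF, −78 °C), B(Oi-Pr)3 and acidic work-up should give (2,5-dimethoxy-3-methylphenyl)boronic acid F5. Chan–Lam coupling of F5 with 7 (catalytic Cu(OAc)2, pyridine, molecular sieves, CH2Cl2, O2) tolerates the aryl bromide and should give tert-butyl 3-bromo-2-(2,5-dimethoxy-3-methylphenoxy)-4-methoxy-6-methylbenzoate F6. Oxidative demethylation with (NH4)2Ce(NO3)6 in CH3CN/H2O at 0 °C acts on the more electron-rich trioxygenated ring and returns to the route at 10.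

**Step 11.**
- Most likely failure: slow oxidative addition into the electron-rich C–Br bond flanked by methoxy and aryloxy groups. The aryl palladium species may then be reduced by the silane before CO inserts (hydrodebromination). Opening of the lactone by base at 90 °C is a second concern.
- Fallback: it sets out from 15 and avoids both hydride and CO. Stille coupling with tributyl(vinyl)stannane (Pd(PPh3)4, toluene, 100 °C) should give the vinyl depsidone F7, which is 15 with CH=CH2 in place of Br. Lemieux–Johnson cleavage (catalytic OsO4, NaIO4, 2,6-lutidine, dioxane/H2O) returns to the route at 16.

**Step 10.**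
- Most likely failure: rearrangement of the activated ester to the N-acylurea, because the phenol flanked by methyl and aryloxy attacks the crowded acyl carbon slowly. Intermolecular esterification may also compete.
- Fallback: it sets out from 13 and merges steps 9 and 10 without a carbodiimide. CF3CO2H cleaves the tert-butyl ester to 14 in the flask. Trifluoroacetic anhydride then converts the acid into the mixed anhydride 3-bromo-2-[(6-hydroxy-2,2,5-trimethyl-4-oxochroman-7-yl)oxy]-4-methoxy-6-methylbenzoic trifluoroacetic anhydride F8. This doubly ortho-substituted aroyl trifluoroacetate ionises readily towards an acylium ion, which the neighbouring phenol captures, returning to the route at 15. Any phenol trifluoroacetate is removed on bicarbonate work-up.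

## Further compounds

F1 | step 8 | tert-butyl 3-bromo-2-(2,5-dihydroxy-3-methylphenoxy)-4-methoxy-6-methylbenzoate | CC(C)(C)OC(=O)c1c(C)cc(OC)c(Br)c1Oc1cc(O)cc(C)c1O
F2 | step 8 | tert-butyl 3-bromo-2-{2-hydroxy-3-methyl-5-[(3-methylbut-2-enoyl)oxy]phenoxy}-4-methoxy-6-methylbenzoate | CC(C)(C)OC(=O)c1c(C)cc(OC)c(Br)c1Oc1cc(OC(=O)C=C(C)C)cc(C)c1O
F3 | step 7 | 2-bromo-6-methylbenzene-1,4-diol | Cc1cc(O)cc(Br)c1O
F4 | step 7 | 1-bromo-2,5-dimethoxy-3-methylbenzene | COc1cc(C)c(OC)c(Br)c1
F5 | step 7 | (2,5-dimethoxy-3-methylphenyl)boronic acid | COc1cc(C)c(OC)c(B(O)O)c1
F6 | step 7 | tert-butyl 3-bromo-2-(2,5-dimethoxy-3-methylphenoxy)-4-methoxy-6-methylbenzoate | CC(C)(C)OC(=O)c1c(C)cc(OC)c(Br)c1Oc1cc(OC)cc(C)c1OC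
F7 | step 11 | vinyl depsidone (15 with CH=CH2 in place of Br) | Cc1cc(OC)c(C=C)c2c1C(=O)Oc1c(cc3c(c1C)C(=O)CC(C)(C)O3)O2
F8 | step 10 | 3-bromo-2-[(6-hydroxy-2,2,5-trimethyl-4-oxochroman-7-yl)oxy]-4-methoxy-6-methylbenzoic trifluoroacetic anhydride | Cc1cc(OC)c(Br)c(Oc2cc3OC(C)(C)CC(=O)c3c(C)c2O)c1C(=O)OC(=O)C(F)(F)F
A1 | alternative 1 | tricyclic depsidone with a free ring B phenol para to the ester oxygen (ring D absent) | Cc1cc(OC)c(C=O)c2c1C(=O)Oc1c(C)cc(O)cc1O2
A2 | alternative 1 | 3-formyl-2-(3-hydroxy-5-methylphenoxy)-4-methoxy-6-methylbenzoic acid | Cc1cc(OC)c(C=O)c(Oc2cc(O)cc(C)c2)c1C(=O)O
A3 | alternative 2 | mollicellin B with the formyl group as a tert-butyldimethylsilyl-protected hydroxymethyl group | Cc1cc(O)c(CO[Si](C)(C)C(C)(C)C)c2c1C(=O)Oc1c(cc3c(c1C)C(=O)CC(C)(C)O3)O2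
A4 | alternative 2 | 7-{[3-(tert-butyldimethylsilyloxy)prop-1-yn-1-yl]oxy}-2,2,5-trimethyl-4-oxochroman-6-yl 2-diazo-4-methyl-3-oxopent-4-enoate | CC(=C)C(=O)C(=[N+]=[N-])C(=O)Oc1c(OC#CCO[Si](C)(C)C(C)(C)C)cc2OC(C)(C)CC(=O)c2c1C
A5 | alternative 3 | 7-fluoro-2,2,5-trimethyl-4-oxochroman-6-yl 2,4-dihydroxy-6-methylbenzoate | Cc1cc(O)cc(O)c1C(=O)Oc1c(F)cc2OC(C)(C)CC(=O)c2c1C
A6 | alternative 3 | 7-fluoro-6-hydroxy-2,2,5-trimethylchroman-4-one | Cc1c(O)c(F)cc2OC(C)(C)CC(=O)c12
A7 | alternative 3 | 6-(2,4-dioxopentyl)-2,2-dimethyl-4H-1,3-dioxin-4-one | CC(=O)CC(=O)CC1=CC(=O)OC(C)(C)O1
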